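Locants follow the C19 chain: pentyl C1–C5, oxolane O/C6/C7/C8/C9, carbinol C10, terminal alkene C18=C19. The plan rests on cutting the ring O–C9 bond together with the C10–OH bond, because these two oxygens lie syn on what can be an E-C9=C10 alkene. A hydroxyl-directed rhenium(VII) syn-oxidative cyclisation of the acyclic (6S,7S)-6-hydroxy-9E,18-dien-7-yl stearate closes the oxolane and sets C9 (2,5-trans) and C10 (threo). It also unveils the free C10 hydroxyl in the final operation, with the C7 stearate already installed and C18=C19 spared. The precursor arises from a Sharpless epoxide of oct-1-en-3-ol, an E-alkenylalanate and a Mitsunobu inversion with stearic acid.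

Key step: step 7

Step 1
Reactants: 1 (±)-oct-1-en-3-ol
Product: 2 (1S)-1-[(2R)-oxiran-2-yl]hexan-1-ol (erythro epoxy alcohol; C6 S, C7 R)
Conditions: Ti(OiPr)4 (cat.), L-(+)-DIPT (cat.), t-BuOOH (0.45 equiv), 4 Å MS, CH2Cl2, −20 °C
Reagents that add atoms: tert-butyl hydroperoxide, CC(C)(C)OO
Why: Sharpless asymmetric epoxidation run as a kinetic resolution: with L-(+)-DIPT the (S)-alcohol is the fast-reacting enantiomer and is epoxidised on the catalyst-preferred face with erythro selectivity, which fixes C6 as S and sets C7 as R, while the (R)-alcohol stays behind and is separated.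

Step 2
Reactants: 2 (1S)-1-[(2R)-oxiran-2-yl]hexan-1-ol
Product: 3 tert-butyl(dimethyl){(1S)-1-[(2R)-oxiran-2-yl]hexyloxy}silane
Conditions: TBSCl, imidazole, DMF, rt
Reagents that add atoms: tert-butyldimethylsilyl chloride, CC(C)(C)[Si](C)(C)Cl
Why: Standard silyl ether protection of a secondary alcohol masks O6, so that only O7 is free once the epoxide is opened; no stereocentre is touched.

Step 3
Reactants: 4 9-bromonon-1-ene; 5 lithium acetylide–ethylenediamine complex
Product: 6 undec-1-en-10-yne
Conditions: DMSO, 0 °C to rt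
Reagents that add atoms: none
Why: SN2 alkylation of lithium acetylide by a primary bromide in a dipolar aprotic solvent, to which the isolated terminal alkene is inert.

Step 4
Reactants: 6 undec-1-en-10-yne; 3 tert-butyl(dimethyl){(1S)-1-[(2R)-oxiran-2-yl]hexyloxy}silane
Product: 9 (6S,7R,9E)-6-[(tert-butyldimethylsilyl)oxy]nonadeca-9,18-dien-7-ol, via E-alkenylalane 7 (not isolated), via lithium alanate 8 (not isolated)
Conditions: 6, DIBAL-H (1 equiv), hexane, 50 °C; n-BuLi, 0 °C; then 3, THF, 0 °C to rt; aq. work-up
Reagents that add atoms: none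
Why: Syn-hydroalumination of the terminal alkyne (faster than that of the 1-alkene) gives the E-alkenylalane, whose ate complex transfers the alkenyl group with retention of geometry to the unsubstituted epoxide carbon C8 in an SN2 epoxide opening, so the E-C9=C10 geometry is set and C6 and C7 are untouched.

Step 5
Reactants: 9 (6S,7R,9E)-6-[(tert-butyldimethylsilyl)oxy]nonadeca-9,18-dien-7-ol; 10 octadecanoic (stearic) acid
Product: 11 (6S,7S,9E)-6-[(tert-butyldimethylsilyl)oxy]nonadeca-9,18-dien-7-yl octadecanoate
Conditions: PPh3, DIAD, toluene, 0 °C to rt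
Reagents that add atoms: none
Why: Mitsunobu esterification: stearate displaces the C7 oxyphosphonium group in an SN2 process, which inverts C7 from R to S and installs the ester of the target in the same operation, O6 being silylated.

Step 6
Reactants: 11 (6S,7S,9E)-6-[(tert-butyldimethylsilyl)oxy]nonadeca-9,18-dien-7-yl octadecanoate
Product: 12 (6S,7S,9E)-6-hydroxynonadeca-9,18-dien-7-yl octadecanoate
Conditions: HF·pyridine, pyridine, THF, 0 °C to rt
Reagents that add atoms: none
Why: Fluoride-mediated desilylation in a weakly acidic buffered medium frees O6 without base, which should suppress the 1,2-acyl shift from O7 to O6; the alcohol is taken on without delay.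

Step 7
Reactants: 12 (6S,7S,9E)-6-hydroxynonadeca-9,18-dien-7-yl octadecanoate
Product: 15 (2S,3S,5R)-5-[(1R)-1-hydroxydec-9-en-1-yl]-2-pentyloxolan-3-yl octadecanoate (target), via C6 perrhenate ester 13 (not isolated), via rhenium(V) C10 alkoxide 14 (not isolated)
Conditions: Re2O7 (2 equiv), 2,6-lutidine, CH2Cl2, 0 °C to rt; then H2O
Reagents that add atoms: dirhenium heptoxide, O=[Re](=O)(=O)O[Re](=O)(=O)=O
Why: The C6 hydroxyl condenses with Re2O7 to the alkyl perrhenate 13, whose RO–Re=O unit adds suprafacially across the tethered C9=C10 bond (formal [3+2], or [2+2] followed by alkoxide migration) to give the rhenium(V) alkoxide 14, which water hydrolyses to 15. The closest known reaction type is the rhenium(VII)-mediated hydroxyl-directed syn-oxidative cyclisation of bis-homoallylic alcohols, an established entry to trans-oxolanes flanked by threo carbinols. The oxolane O/C6/C7/C8/C9 closes in the 5-exo-trig mode by O6–C9 bond formation. C9 is controlled by C6 and C7: pentyl and stearoyloxy share one face of the envelope-like transition state, so the alkene chain takes the opposite face (2,5-trans, 9R), the alternative being an all-cis array. C10 follows from the syn-stereospecific addition to the E-alkene (threo, 10R). The step needs chemoselectivity for C9=C10 over C18=C19 and O6 as the only nucleophile; the covalent O6–Re tether secures the first (the terminal alkene is out of reach), and O7 being blocked as the very ester the target keeps secures the second.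

Compound list
1 | (±)-oct-1-en-3-ol | C=CC(O)CCCCC | starting material
2 | (1S)-1-[(2R)-oxiran-2-yl]hexan-1-ol | CCCCC[C@H](O)[C@H]1CO1 | intermediate
3 | tert-butyl(dimethyl){(1S)-1-[(2R)-oxiran-2-yl]hexyloxy}silane | CCCCC[C@H](O[Si](C)(C)C(C)(C)C)[C@H]1CO1 | intermediate
4 | 9-bromonon-1-ene | C=CCCCCCCCBr | starting material
5 | lithium acetylide–ethylenediamine complex | [Li]C#C.NCCN | starting material
6 | undec-1-en-10-yne | C=CCCCCCCCC#C | intermediate
7 | diisobutyl[(1E)-undeca-1,10-dien-1-yl]alane (not isolated) | C=CCCCCCCC/C=C/[Al](CC(C)C)CC(C)C | intermediate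
8 | lithium butyl(diisobutyl)[(1E)-undeca-1,10-dien-1-yl]alanate (not isolated) | [Li+].C=CCCCCCCC/C=C/[Al-](CCCC)(CC(C)C)CC(C)C | intermediate
9 | (6S,7R,9E)-6-[(tert-butyldimethylsilyl)oxy]nonadeca-9,18-dien-7-ol | CCCCC[C@H](O[Si](C)(C)C(C)(C)C)[C@H](O)C/C=C/CCCCCCCC=C | intermediate
10 | octadecanoic (stearic) acid | CCCCCCCCCCCCCCCCCC(=O)O | starting material
11 | (6S,7S,9E)-6-[(tert-butyldimethylsilyl)oxy]nonadeca-9,18-dien-7-yl octadecanoate | CCCCC[C@H](O[Si](C)(C)C(C)(C)C)[C@@H](OC(=O)CCCCCCCCCCCCCCCCC)C/C=C/CCCCCCCC=C | intermediate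
12 | (6S,7S,9E)-6-hydroxynonadeca-9,18-dien-7-yl octadecanoate | CCCCC[C@H](O)[C@@H](OC(=O)CCCCCCCCCCCCCCCCC)C/C=C/CCCCCCCC=C | intermediate
13 | C6 perrhenate ester of 12 (not isolated) | CCCCC[C@H](O[Re](=O)(=O)=O)[C@@H](OC(=O)CCCCCCCCCCCCCCCCC)C/C=C/CCCCCCCC=C | intermediate
14 | rhenium(V) C10 alkoxide of 15 (not isolated) | C=CCCCCCCC[C@@H](O[Re](=O)=O)[C@H]1C[C@H](OC(=O)CCCCCCCCCCCCCCCCC)[C@H](CCCCC)O1 | intermediate
15 | (2S,3S,5R)-5-[(1R)-1-hydroxydec-9-en-1-yl]-2-pentyloxolan-3-yl octadecanoate | C=CCCCCCCC[C@@H](O)[C@H]1C[C@H](OC(=O)CCCCCCCCCCCCCCCCC)[C@H](CCCCC)O1 | target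

Total step count: 7. Longest linear sequence: 6 (steps 1, 2, 4, 5, 6, 7).

Steps most likely to fail

Step 7. The perrhenate may add sluggishly next to the electron-poor acyloxy carbon, the 2,5-trans preference may erode, or the acyl group may shift between O7 and O6 before ring closure. The fallback sets out from 11 and comes back at 15, replacing the one-step syn process by an anti epoxide route with correction at C10.
- Shi epoxidation of 11 with the enantiomeric (L-fructose-type) ketone and Oxone should give the (9S,10S)-epoxide F1. It should be selective for the trans-disubstituted alkene over the terminal one.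
- HF·pyridine followed by catalytic CSA frees O6, which opens the epoxide 5-exo at C9 with inversion to the 10-epi oxolane alcohol F2.
- Dess–Martin oxidation gives the oxolanyl ketone F3.
- Felkin–Anh-controlled reduction with L-Selectride at −78 °C should deliver the threo alcohol 15.

Step 5. SN2 displacement at C7 next to the silyloxy-bearing carbon may be slow. Elimination towards the conjugated diene or partial retention through an acyloxyphosphonium pathway may then compete. The fallback sets out from 9 and comes back at 11, setting C7 by 1,2-induction instead of substitution.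
- Buffered Dess–Martin oxidation gives the α-silyloxy ketone F4.
- Non-chelating hydride reduction (L-Selectride, −78 °C) under Felkin–Anh control should give the syn alcohol F5.
- Steglich esterification (EDC, DMAP) of the syn alcohol with 10 gives 11.

Step 4. Hydroalumination of the terminal alkene or metallation of the alkyne C–H may compete. Alkenyl transfer to the hindered epoxide may be slow, and the silyl group may migrate in the alkoxide. The fallback sets out from 6 and 3 and comes back at 9.
- Deprotonation of 6 with n-BuLi and BF3·OEt2-promoted opening of 3 at −78 °C (Yamaguchi–Hirao alkynylation) gives the homopropargylic alcohol F6.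
- Dissolving-metal trans reduction (Na, NH3, THF, −33 °C) should convert the alkyne into the E-alkene 9 without touching the isolated terminal alkene.

Further compounds
F1 | step 7 | (6S,7S,9S,10S)-6-[(tert-butyldimethylsilyl)oxy]-9,10-epoxynonadec-18-en-7-yl octadecanoate | CCCCC[C@H](O[Si](C)(C)C(C)(C)C)[C@@H](OC(=O)CCCCCCCCCCCCCCCCC)C[C@@H]1O[C@H]1CCCCCCCC=C
F2 | step 7 | (2S,3S,5R)-5-[(1S)-1-hydroxydec-9-en-1-yl]-2-pentyloxolan-3-yl octadecanoate | C=CCCCCCCC[C@H](O)[C@H]1C[C@H](OC(=O)CCCCCCCCCCCCCCCCC)[C@H](CCCCC)O1
F3 | step 7 | (2S,3S,5R)-5-(dec-9-enoyl)-2-pentyloxolan-3-yl octadecanoate | C=CCCCCCCCC(=O)[C@H]1C[C@H](OC(=O)CCCCCCCCCCCCCCCCC)[C@H](CCCCC)O1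
F4 | step 5 | (6S,9E)-6-[(tert-butyldimethylsilyl)oxy]nonadeca-9,18-dien-7-one | CCCCC[C@H](O[Si](C)(C)C(C)(C)C)C(=O)C/C=C/CCCCCCCC=C
F5 | step 5 | (6S,7S,9E)-6-[(tert-butyldimethylsilyl)oxy]nonadeca-9,18-dien-7-ol | CCCCC[C@H](O[Si](C)(C)C(C)(C)C)[C@@H](O)C/C=C/CCCCCCCC=C
F6 | step 4 | (6S,7R)-6-[(tert-butyldimethylsilyl)oxy]nonadec-18-en-9-yn-7-ol | CCCCC[C@H](O[Si](C)(C)C(C)(C)C)[C@H](O)CC#CCCCCCCCC=C
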